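The butyrolactone is disconnected at the two exocyclic C–CH2 bonds on its C3–C4 edge. Lactone C4, its ring O–CH2 (C5) and its benzylic CH2 are the three-carbon skeleton of (S)-epichlorohydrin, stored as a malonate-derived cyclopropane-fused lactone whose cyclopropane CH2 becomes the benzylic carbon. In one operation a copper-catalysed guaiacyl Grignard reagent opens this doubly activated cyclopropane at its CH2 (aryl–CH2 bond) and the released lactone–ester enolate is benzylated at C3 by the complete (2S,3R)-dihydrobenzofuran bromide (C3–CH2 bond). The precursor is ethyl (1R,5S)-2-oxo-3-oxabicyclo[3.1.0]hexane-1-carboxylate, which already carries C4 in its final configuration.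

Key step: step 14

Remark on the chemistry: C7 of the dihydrobenzofuran is a free OH in the target, so this oxygen must enter as a benzyl ether (a vanillin-type 7-methoxy group could not be cleaved beside the two guaiacyl methoxy groups); the route therefore starts from 3-(benzyloxy)-4-hydroxybenzaldehyde (assumed to be a catalogue compound), and the primary alcohol is carried as a TBDPS ether, which should withstand the acetal hydrolysis and the Krapcho conditions better than TBS.

**Step 1**
Reactants: 1 (S)-epichlorohydrin; 2 diethyl malonate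
Product: 5 ethyl (1R,5S)-2-oxo-3-oxabicyclo[3.1.0]hexane-1-carboxylate, via epoxide 3 (not isolated), via cyclopropane alkoxide 4 (not isolated)
Conditions: NaOEt (1.05 equiv), EtOH, rt → reflux
Reagents that add atoms: none
Why: Malonate alkylation–cyclopropanation–lactonisation cascade in which sodiomalonate opens the epoxide at its CH2, the alkoxide expels chloride to give epoxide 3, the malonate carbanion closes the cyclopropane by 3-exo-tet attack with inversion at the epichlorohydrin carbon (4) and the alkoxide lactonises onto an ester, so that C5 comes from the chiral pool and C1 is fixed by the cis ring fusion.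

**Step 2**
Reactants: 6 4-bromo-2-methoxyphenol
Product: 7 1-(benzyloxy)-4-bromo-2-methoxybenzene
Conditions: BnBr, K2CO3, DMF, rt
Reagents that add atoms: benzyl bromide, BrCc1ccccc1
Why: Williamson etherification of the phenoxide protects the guaiacol oxygen for the organomagnesium chemistry.

**Step 3**
Reactants: 7 1-(benzyloxy)-4-bromo-2-methoxybenzene
Product: 8 [4-(benzyloxy)-3-methoxyphenyl]magnesium bromide (THF solution, titrated and used directly)
Conditions: Mg turnings, I2 (cat.), THF, 45 °C
Reagents that add atoms: magnesium, [Mg]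
Why: Grignard formation by insertion of magnesium into the aryl C–Br bond is routine for this electron-rich bromide, and the benzyl ether is inert to it.

**Step 4**
Reactants: 9 3-(benzyloxy)-4-hydroxybenzaldehyde
Product: 10 3-(benzyloxy)-4-hydroxy-5-iodobenzaldehyde
Conditions: NIS (1.05 equiv), TFA (cat.), MeCN, rt
Reagents that add atoms: N-iodosuccinimide, O=C1CCC(=O)N1I
Why: Electrophilic aromatic iodination is directed by the phenol to its only free ortho position, the para position being blocked by the formyl group, as in the iodination of vanillin.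

**Step 5**
Reactants: 10 3-(benzyloxy)-4-hydroxy-5-iodobenzaldehyde; 11 [4-(benzyloxy)-3-methoxyphenyl]methanol
Product: 12 3-(benzyloxy)-4-{[4-(benzyloxy)-3-methoxyphenyl]methoxy}-5-iodobenzaldehyde
Conditions: PPh3, DIAD, THF, 0 °C → rt
Reagents that add atoms: none
Why: Mitsunobu etherification of the acidic, formyl-activated phenol with the primary benzylic alcohol installs the ArO–CH2–Ar' unit whose CH2 becomes C2 of the dihydrobenzofuran.

**Step 6**
Reactants: 12 aryl benzyl ether aldehyde
Product: 13 dimethyl acetal of 12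
Conditions: HC(OMe)3, PPTS (cat.), MeOH, 40 °C; Et3N quench
Reagents that add atoms: trimethyl orthoformate, COC(OC)OC
Why: Acid-catalysed acetalisation with orthoformate as water scavenger masks the aldehyde against the zinc enolate, diazo-transfer and hydride steps, PPTS being mild enough to spare the p-alkoxybenzyl aryl ether.

**Step 7**
Reactants: 13 aryl iodide acetal
Product: 14 methyl arylacetate
Conditions: BrZnCH2CO2Me (from BrCH2CO2Me, Zn, TMSCl cat., THF), Pd2(dba)3 (2.5 mol%), XPhos (6 mol%), THF, 60 °C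
Reagents that add atoms: methyl bromoacetate (as its zinc enolate), COC(=O)CBr
Why: Negishi-type cross-coupling of the aryl iodide with the Reformatsky zinc enolate (palladium-catalysed α-arylation of an acetate) gives the arylacetate directly and tolerates the acetal and the benzyl ethers.

**Step 8**
Reactants: 14 methyl arylacetate
Product: 15 methyl aryldiazoacetate
Conditions: p-ABSA, DBU, MeCN, 0 °C → rt
Reagents that add atoms: 4-acetamidobenzenesulfonyl azide, CC(=O)Nc1ccc(cc1)S(=O)(=O)N=[N+]=[N-]
Why: Regitz diazo transfer from the sulfonyl azide to the DBU-generated arylacetate enolate gives the donor/acceptor diazo ester.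

**Step 9**
Reactants: 15 methyl aryldiazoacetate
Product: 17 methyl (2S,3S)-trans-2-aryl-2,3-dihydrobenzofuran-3-carboxylate, via cis ester 16 (not isolated)
Conditions: Rh2(R-PTTL)4 (1 mol%), toluene, −60 °C; then NaOMe, MeOH, 0 °C → rt
Reagents that add atoms: none
Why: Intramolecular Rh(II)-carbenoid 1,5 C–H insertion into the electron-rich ArO–CH2–Ar' methylene closes the dihydrofuran ring, the chiral N-phthaloyl-tert-leucinate catalyst selecting the carbenoid face so that C2 should form as 2S in the kinetic cis ester 16 (by analogy with the sense reported for this catalyst family on ortho-benzyloxy aryldiazoacetates), and methoxide then epimerises only the enolisable C3 to the more stable trans (2S,3S) ester.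

**Step 10**
Reactants: 17 trans methyl ester
Product: 18 [(2S,3R)-2-aryl-5-(dimethoxymethyl)-2,3-dihydrobenzofuran-3-yl]methanol
Conditions: LiAlH4, THF, 0 °C
Reagents that add atoms: none
Why: Hydride reduction of the ester gives the primary alcohol and removes the acidic C3–H, so the trans relationship is locked while acetal and benzyl ethers stay untouched.

**Step 11**
Reactants: 18 primary alcohol
Product: 19 TBDPS ether of 18
Conditions: TBDPSCl, imidazole, DMF, rt
Reagents that add atoms: tert-butyl(chloro)diphenylsilane, CC(C)(C)[Si](Cl)(c1ccccc1)c1ccccc1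
Why: Imidazole-promoted silylation gives a primary TBDPS ether that tolerates dilute acid, Appel conditions, organomagnesium and copper reagents and hot chloride in DMSO.

**Step 12**
Reactants: 19 TBDPS ether acetal
Product: 21 5-(hydroxymethyl)dihydrobenzofuran, via aldehyde 20 (not isolated)
Conditions: PPTS (cat.), acetone–H2O, rt; evaporate acetone; NaBH4, MeOH–THF, 0 °C
Reagents that add atoms: water, O
Why: Mild acid hydrolysis of the electron-rich benzaldehyde acetal gives aldehyde 20 without touching the TBDPS ether, and borohydride reduction in the same flask delivers the benzylic alcohol.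

**Step 13**
Reactants: 21 benzylic alcohol
Product: 22 5-(bromomethyl)dihydrobenzofuran (used at once as a solution)
Conditions: CBr4, PPh3, CH2Cl2, 0 °C
Reagents that add atoms: carbon tetrabromide, BrC(Br)(Br)Br
Why: Appel bromination converts the benzylic alcohol into the bromide under neutral conditions through the alkoxyphosphonium bromide, which suits a labile p-alkoxybenzyl bromide.

**Step 14**
Reactants: 5 ethyl (1R,5S)-2-oxo-3-oxabicyclo[3.1.0]hexane-1-carboxylate; 8 [4-(benzyloxy)-3-methoxyphenyl]magnesium bromide; 22 5-(bromomethyl)dihydrobenzofuran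
Product: 24 ethyl (3S,4S)-3,4-bis(arylmethyl)-2-oxooxolane-3-carboxylate, via bromomagnesium enolate 23 (not isolated)
Conditions: 5 (1.4 equiv), CuI (10 mol%), THF, −30 °C, add 8 (1.3 equiv), −30 → 0 °C; then 22 (1.0 equiv), DMPU, 0 °C → rt
Reagents that add atoms: none
Why: Proposed new method: the arylcopper species formed from 8 and catalytic CuI attacks the unsubstituted cyclopropane carbon C6 of 5 in an SN2-like homoconjugate addition, the C1–C6 bond breaking because lactone and ester carbonyls both stabilise the developing charge, so ring strain is released into the chelated lactone–ester enolate 23, which is then C-benzylated by 22 once DMPU is added. The closest known chemistry is the copper-catalysed Grignard opening of 2-oxo-3-oxabicyclo[3.1.0]hexane-1-carboxylates followed, after isolation, by alkylation of the α-alkoxycarbonyl lactone with a benzylic halide; only the omission of the isolation is new. No ring is closed; the three-membered ring is opened and the lactone ring is kept. Lactone C4 is the untouched C5 of 5 and keeps the configuration derived from epichlorohydrin, while the new quaternary C3 should be set by approach of 22 anti to the C4 arylmethyl group, which has no lasting consequence because C3 is re-set after loss of the ester. The step needs attack at the cyclopropane CH2 instead of carbonyl addition, secured by copper catalysis and the geminal acceptors, and C- instead of O-alkylation, secured by the soft benzylic bromide and the malonate-type enolate. Using 5 in slight excess over 8 leaves no aryl metal to cross-couple with bromide 22, which is the limiting component.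

**Step 15**
Reactants: 24 α-ethoxycarbonyl bis(arylmethyl) lactone
Product: 25 (3S,4S)-trans-3,4-bis(arylmethyl)oxolan-2-one (benzyl and TBDPS protected)
Conditions: LiCl, H2O, DMSO, 140 °C; then DBU, 60 °C
Reagents that add atoms: none
Why: Krapcho dealkoxycarbonylation (chloride attacks the ethyl group, the carboxylate loses CO2 and the lactone enolate is protonated) removes the ester, and base equilibration of the epimerisable C3 then funnels the material into the more stable trans lactone under control of C4.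

**Step 16**
Reactants: 25 protected trans lactone
Product: 26 tri-O-benzyl primary alcohol
Conditions: TBAF, AcOH, THF, rt
Reagents that add atoms: none
Why: Fluoride-induced cleavage of the Si–O bond, buffered with acetic acid to spare the lactone and its C3 centre, frees the primary alcohol.

**Step 17**
Reactants: 26 tri-O-benzyl primary alcohol
Product: 27 target
Conditions: H2 (1 atm), 10% Pd/C, EtOAc–MeOH, rt
Reagents that add atoms: none
Why: Catalytic hydrogenolysis cleaves the three aryl benzyl ethers quickly at room temperature and atmospheric pressure, conditions under which the cyclic benzylic ether of the dihydrobenzofuran, the lactone and the methoxy groups should be retained.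

**Compound list**

1 | (S)-epichlorohydrin, (2S)-2-(chloromethyl)oxirane | ClC[C@@H]1CO1 | starting material
2 | diethyl malonate | CCOC(=O)CC(=O)OCC | starting material
3 | diethyl 2-{[(2S)-oxiran-2-yl]methyl}propanedioate (present as its sodium enolate) | CCOC(=O)C(C[C@H]1CO1)C(=O)OCC | intermediate
4 | sodium alkoxide of diethyl (2S)-2-(hydroxymethyl)cyclopropane-1,1-dicarboxylate | CCOC(=O)C1(C(=O)OCC)C[C@@H]1C[O-].[Na+] | intermediate
5 | ethyl (1R,5S)-2-oxo-3-oxabicyclo[3.1.0]hexane-1-carboxylate | CCOC(=O)[C@@]12C[C@@H]1COC2=O | intermediate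
6 | 4-bromo-2-methoxyphenol | COc1cc(Br)ccc1O | starting material
7 | 1-(benzyloxy)-4-bromo-2-methoxybenzene | COc1cc(Br)ccc1OCc1ccccc1 | intermediate
8 | [4-(benzyloxy)-3-methoxyphenyl]magnesium bromide | COc1cc([Mg]Br)ccc1OCc1ccccc1 | intermediate
9 | 3-(benzyloxy)-4-hydroxybenzaldehyde | O=Cc1ccc(O)c(OCc2ccccc2)c1 | starting material
10 | 3-(benzyloxy)-4-hydroxy-5-iodobenzaldehyde | O=Cc1cc(I)c(O)c(OCc2ccccc2)c1 | intermediate
11 | [4-(benzyloxy)-3-methoxyphenyl]methanol | COc1cc(CO)ccc1OCc1ccccc1 | starting material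
12 | 3-(benzyloxy)-4-{[4-(benzyloxy)-3-methoxyphenyl]methoxy}-5-iodobenzaldehyde | O=Cc1cc(I)c(OCc2ccc(OCc3ccccc3)c(OC)c2)c(OCc2ccccc2)c1 | intermediate
13 | 1-(benzyloxy)-2-{[4-(benzyloxy)-3-methoxyphenyl]methoxy}-5-(dimethoxymethyl)-3-iodobenzene | COC(OC)c1cc(I)c(OCc2ccc(OCc3ccccc3)c(OC)c2)c(OCc2ccccc2)c1 | intermediate
14 | methyl 2-[3-(benzyloxy)-2-{[4-(benzyloxy)-3-methoxyphenyl]methoxy}-5-(dimethoxymethyl)phenyl]acetate | COC(=O)Cc1cc(C(OC)OC)cc(OCc2ccccc2)c1OCc1ccc(OCc2ccccc2)c(OC)c1 | intermediate
15 | methyl 2-diazo-2-[3-(benzyloxy)-2-{[4-(benzyloxy)-3-methoxyphenyl]methoxy}-5-(dimethoxymethyl)phenyl]acetate | COC(=O)C(=[N+]=[N-])c1cc(C(OC)OC)cc(OCc2ccccc2)c1OCc1ccc(OCc2ccccc2)c(OC)c1 | intermediate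
16 | methyl (2S,3R)-7-(benzyloxy)-2-[4-(benzyloxy)-3-methoxyphenyl]-5-(dimethoxymethyl)-2,3-dihydro-1-benzofuran-3-carboxylate (2,3-cis) | COC(OC)c1cc(OCc2ccccc2)c2c(c1)[C@@H](C(=O)OC)[C@@H](c1ccc(OCc3ccccc3)c(OC)c1)O2 | intermediate
17 | methyl (2S,3S)-7-(benzyloxy)-2-[4-(benzyloxy)-3-methoxyphenyl]-5-(dimethoxymethyl)-2,3-dihydro-1-benzofuran-3-carboxylate (2,3-trans) | COC(OC)c1cc(OCc2ccccc2)c2c(c1)[C@H](C(=O)OC)[C@@H](c1ccc(OCc3ccccc3)c(OC)c1)O2 | intermediate
18 | [(2S,3R)-7-(benzyloxy)-2-[4-(benzyloxy)-3-methoxyphenyl]-5-(dimethoxymethyl)-2,3-dihydro-1-benzofuran-3-yl]methanol (2,3-trans) | COC(OC)c1cc(OCc2ccccc2)c2c(c1)[C@H](CO)[C@@H](c1ccc(OCc3ccccc3)c(OC)c1)O2 | intermediate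
19 | {[(2S,3R)-7-(benzyloxy)-2-[4-(benzyloxy)-3-methoxyphenyl]-5-(dimethoxymethyl)-2,3-dihydro-1-benzofuran-3-yl]methoxy}(tert-butyl)diphenylsilane | COC(OC)c1cc(OCc2ccccc2)c2c(c1)[C@H](CO[Si](c1ccccc1)(c1ccccc1)C(C)(C)C)[C@@H](c1ccc(OCc3ccccc3)c(OC)c1)O2 | intermediate
20 | (2S,3R)-7-(benzyloxy)-2-[4-(benzyloxy)-3-methoxyphenyl]-3-{[(tert-butyldiphenylsilyl)oxy]methyl}-2,3-dihydro-1-benzofuran-5-carbaldehyde | O=Cc1cc(OCc2ccccc2)c2c(c1)[C@H](CO[Si](c1ccccc1)(c1ccccc1)C(C)(C)C)[C@@H](c1ccc(OCc3ccccc3)c(OC)c1)O2 | intermediate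
21 | [(2S,3R)-7-(benzyloxy)-2-[4-(benzyloxy)-3-methoxyphenyl]-3-{[(tert-butyldiphenylsilyl)oxy]methyl}-2,3-dihydro-1-benzofuran-5-yl]methanol | OCc1cc(OCc2ccccc2)c2c(c1)[C@H](CO[Si](c1ccccc1)(c1ccccc1)C(C)(C)C)[C@@H](c1ccc(OCc3ccccc3)c(OC)c1)O2 | intermediate
22 | {[(2S,3R)-7-(benzyloxy)-2-[4-(benzyloxy)-3-methoxyphenyl]-5-(bromomethyl)-2,3-dihydro-1-benzofuran-3-yl]methoxy}(tert-butyl)diphenylsilane | BrCc1cc(OCc2ccccc2)c2c(c1)[C@H](CO[Si](c1ccccc1)(c1ccccc1)C(C)(C)C)[C@@H](c1ccc(OCc3ccccc3)c(OC)c1)O2 | intermediate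
23 | bromomagnesium enolate of ethyl (4S)-4-{[4-(benzyloxy)-3-methoxyphenyl]methyl}-2-oxooxolane-3-carboxylate | CCOC(O[Mg]Br)=C1C(=O)OC[C@H]1Cc1ccc(OCc2ccccc2)c(OC)c1 | intermediate
24 | ethyl (3S,4S)-4-{[4-(benzyloxy)-3-methoxyphenyl]methyl}-3-{[(2S,3R)-7-(benzyloxy)-2-[4-(benzyloxy)-3-methoxyphenyl]-3-{[(tert-butyldiphenylsilyl)oxy]methyl}-2,3-dihydro-1-benzofuran-5-yl]methyl}-2-oxooxolane-3-carboxylate | COc1cc(C[C@@H]2COC(=O)[C@@]2(C(=O)OCC)Cc2cc(OCc3ccccc3)c3c(c2)[C@H](CO[Si](c2ccccc2)(c2ccccc2)C(C)(C)C)[C@@H](c2ccc(OCc4ccccc4)c(OC)c2)O3)ccc1OCc1ccccc1 | intermediate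
25 | (3S,4S)-4-{[4-(benzyloxy)-3-methoxyphenyl]methyl}-3-{[(2S,3R)-7-(benzyloxy)-2-[4-(benzyloxy)-3-methoxyphenyl]-3-{[(tert-butyldiphenylsilyl)oxy]methyl}-2,3-dihydro-1-benzofuran-5-yl]methyl}oxolan-2-one (3,4-trans) | COc1cc(C[C@@H]2COC(=O)[C@H]2Cc2cc(OCc3ccccc3)c3c(c2)[C@H](CO[Si](c2ccccc2)(c2ccccc2)C(C)(C)C)[C@@H](c2ccc(OCc4ccccc4)c(OC)c2)O3)ccc1OCc1ccccc1 | intermediate
26 | (3S,4S)-4-{[4-(benzyloxy)-3-methoxyphenyl]methyl}-3-{[(2S,3R)-7-(benzyloxy)-2-[4-(benzyloxy)-3-methoxyphenyl]-3-(hydroxymethyl)-2,3-dihydro-1-benzofuran-5-yl]methyl}oxolan-2-one | COc1cc(C[C@@H]2COC(=O)[C@H]2Cc2cc(OCc3ccccc3)c3c(c2)[C@H](CO)[C@@H](c2ccc(OCc4ccccc4)c(OC)c2)O3)ccc1OCc1ccccc1 | intermediate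
27 | (3S,4S)-4-[(4-hydroxy-3-methoxyphenyl)methyl]-3-{[(2S,3R)-7-hydroxy-2-(4-hydroxy-3-methoxyphenyl)-3-(hydroxymethyl)-2,3-dihydro-1-benzofuran-5-yl]methyl}oxolan-2-one | COc1cc(C[C@@H]2COC(=O)[C@H]2Cc2cc(O)c3c(c2)[C@H](CO)[C@@H](c2ccc(O)c(OC)c2)O3)ccc1O | target

**Summary**

Total step count: 17. Longest linear sequence: 14 steps (steps 4–17, from 3-(benzyloxy)-4-hydroxybenzaldehyde).

**Steps most likely to fail**

1. Step 14 (proposed new method). The chelated magnesium enolate may alkylate too slowly, so that protonated mono-substituted lactone is recovered. Residual aryl metal may consume the bromide by cross-coupling, or the labile bromide may ionise and decompose before it is trapped. The fallback uses known chemistry and sets out from 5 and 8. The copper-catalysed ring opening is run alone and quenched with saturated NH4Cl to isolate ethyl (4S)-4-{[4-(benzyloxy)-3-methoxyphenyl]methyl}-2-oxooxolane-3-carboxylate F1 as a mixture of C3 epimers. Its sodium enolate (NaH, DMF, 0 °C) is then alkylated with bromide 22 in a separate operation, and the route is rejoined at 24.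

2. Step 9. Face selection by the catalyst may be insufficient, or of the unexpected sense, on this heavily oxygenated substrate, and C2 integrity may erode through reversible ring opening during the methoxide epimerisation. The fallback replaces catalyst control by auxiliary control with separable diastereomers and sets out from 14. Saponification (LiOH, THF–MeOH–H2O, work-up at pH 5) gives the arylacetic acid F2. Esterification with (2S)-2-hydroxy-1-(pyrrolidin-1-yl)propan-1-one (DCC, DMAP, CH2Cl2) gives the lactamide ester F3, and diazo transfer (p-ABSA, DBU) gives the diazo ester F4. Insertion with the matched enantiomer of Rh2(DOSP)4 in CH2Cl2 is expected, by analogy with closely related 7-alkoxy-2-aryl systems, to give the (2S,3S)-trans dihydrobenzofuran lactamide ester F5 as the major diastereomer, which is purified by chromatography. Reduction with LiBH4 (THF–MeOH, 0 °C) releases the auxiliary and rejoins the route at 18.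

3. Step 15. Dealkoxycarbonylation of the hindered quaternary ester may be incomplete at 140 °C, the silyl ether may be partly lost, and the cis/trans equilibration may stop short. The fallback sets out from 24. Hydrolysis with LiOH (THF–MeOH–H2O, 50 °C) followed by acidification to pH 3 relactonises the hydroxy diacid to the α-carboxy lactone F6 (C3 epimers). Heating in toluene at 100–110 °C effects decarboxylation, and DBU equilibration rejoins the route at 25. Any desilylated material simply anticipates step 16.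

**Further compounds**

F1 | step 14 | ethyl (4S)-4-{[4-(benzyloxy)-3-methoxyphenyl]methyl}-2-oxooxolane-3-carboxylate (C3 epimers) | CCOC(=O)C1C(=O)OC[C@H]1Cc1ccc(OCc2ccccc2)c(OC)c1
F2 | step 9 | 2-[3-(benzyloxy)-2-{[4-(benzyloxy)-3-methoxyphenyl]methoxy}-5-(dimethoxymethyl)phenyl]acetic acid | OC(=O)Cc1cc(C(OC)OC)cc(OCc2ccccc2)c1OCc1ccc(OCc2ccccc2)c(OC)c1
F3 | step 9 | (2S)-1-oxo-1-(pyrrolidin-1-yl)propan-2-yl 2-[3-(benzyloxy)-2-{[4-(benzyloxy)-3-methoxyphenyl]methoxy}-5-(dimethoxymethyl)phenyl]acetate | C[C@H](OC(=O)Cc1cc(C(OC)OC)cc(OCc2ccccc2)c1OCc1ccc(OCc2ccccc2)c(OC)c1)C(=O)N1CCCC1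
F4 | step 9 | (2S)-1-oxo-1-(pyrrolidin-1-yl)propan-2-yl 2-diazo-2-[3-(benzyloxy)-2-{[4-(benzyloxy)-3-methoxyphenyl]methoxy}-5-(dimethoxymethyl)phenyl]acetate | C[C@H](OC(=O)C(=[N+]=[N-])c1cc(C(OC)OC)cc(OCc2ccccc2)c1OCc1ccc(OCc2ccccc2)c(OC)c1)C(=O)N1CCCC1
F5 | step 9 | (2S)-1-oxo-1-(pyrrolidin-1-yl)propan-2-yl (2S,3S)-7-(benzyloxy)-2-[4-(benzyloxy)-3-methoxyphenyl]-5-(dimethoxymethyl)-2,3-dihydro-1-benzofuran-3-carboxylate (2,3-trans) | COC(OC)c1cc(OCc2ccccc2)c2c(c1)[C@H](C(=O)O[C@@H](C)C(=O)N1CCCC1)[C@@H](c1ccc(OCc3ccccc3)c(OC)c1)O2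
F6 | step 15 | (4S)-4-{[4-(benzyloxy)-3-methoxyphenyl]methyl}-3-{[(2S,3R)-7-(benzyloxy)-2-[4-(benzyloxy)-3-methoxyphenyl]-3-{[(tert-butyldiphenylsilyl)oxy]methyl}-2,3-dihydro-1-benzofuran-5-yl]methyl}-2-oxooxolane-3-carboxylic acid (C3 epimers) | COc1cc(C[C@@H]2COC(=O)C2(C(=O)O)Cc2cc(OCc3ccccc3)c3c(c2)[C@H](CO[Si](c2ccccc2)(c2ccccc2)C(C)(C)C)[C@@H](c2ccc(OCc4ccccc4)c(OC)c2)O3)ccc1OCc1ccccc1
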